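**Retrosynthetic overview**

1. Target 30 ⇐ acetonide hydrolysis ⇐ Pd/CO cyclocarbonylation of the C11 alkenyl iodide onto the C6 hydroxyl (C12 and the α-methylene-γ-lactone are made last) ⇐ C9 angelate ⇐ C9 ketone 23.
2. The ten-membered carbocycle of 23 ⇐ twelve-membered lactone 21 [C9(=O)–O–C13] by carbonyl methylenation and Claisen ring contraction (12 → 10 ring atoms). This one operation makes the C7–C8 bond, the C7 stereocentre, the C11=C13 methylene and the C9 carbonyl.
3. Enabling feature: in the carbocycle, the oxygenated C9 and C7 are 1,3-related through C8H2, and C7 carries the exocyclic C11=C13 alkene. This is a γ,δ-unsaturated carbonyl (Claisen) retron whose allyl carbons C13 and C11 lie outside the carbocycle, so its precursor is a lactone two atoms larger. The iodine on C11 enforces A(1,3) control from C6 and later becomes C12 through CO.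
4. 21 ⇐ seco acid 19 (Yamaguchi) ⇐ NHK union at C3–C4 of lactone aldehyde 6 with Z-iodoalkene 14. C2 is bought with (S)-γ-hydroxymethyl-γ-butyrolactone, C6 is set by catalytic asymmetric alkynylation, and C10, C3, C7 and C9 are relayed by substrate control.
5. Order of rings: temporary γ-lactone (starting material) → dioxolane (step 10) → twelve-membered lactone (step 13) → ten-membered carbocycle (step 14) → α-methylene-γ-lactone (step 18).

Key step: step 14

Remark: germacrane numbering is used for all intermediates (ring C1–C10; C11–C13 on C7 with C12 the lactone carbonyl; C14 on C10; C15 on C4). In step 7 the ProPhenol antipode is the one that gives the 4R carbinol.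

**Route**

Step 1
Reactants: 1 (S)-5-(hydroxymethyl)dihydrofuran-2(3H)-one
Product: 2 (S)-5-[(tert-butyldiphenylsilyloxy)methyl]dihydrofuran-2(3H)-one
Conditions: TBDPSCl, imidazole, DMF, 0 °C → rt
Reagents that add atoms: tert-butyl(chloro)diphenylsilane, CC(C)(C)[Si](Cl)(c1ccccc1)c1ccccc1
Why: Standard silylation of the primary alcohol; the bulky ether later shields one face of the lactone enolate.

Step 2
Reactants: 2 (S)-5-[(tert-butyldiphenylsilyloxy)methyl]dihydrofuran-2(3H)-one
Product: 4 (3R,5S)-5-[(tert-butyldiphenylsilyloxy)methyl]-3-methyldihydrofuran-2(3H)-one, via lithium enolate 3 (not isolated)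
Conditions: LDA, THF, −78 °C; then MeI, −78 °C
Reagents that add atoms: iodomethane, CI
Why: Kinetic lactone enolate alkylation in which MeI should approach anti to the C5 silyloxymethyl group, giving the trans lactone and so setting C10 relative to C2.

Step 3
Reactants: 4 (3R,5S)-5-[(tert-butyldiphenylsilyloxy)methyl]-3-methyldihydrofuran-2(3H)-one
Product: 5 (3R,5S)-5-(hydroxymethyl)-3-methyldihydrofuran-2(3H)-one
Conditions: HF·pyridine, THF, 0 °C → rt
Reagents that add atoms: none
Why: Fluoride desilylation under non-basic conditions that leave the lactone and its α-stereocentre untouched.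

Step 4
Reactants: 5 (3R,5S)-5-(hydroxymethyl)-3-methyldihydrofuran-2(3H)-one
Product: 6 (2S,4R)-4-methyl-5-oxotetrahydrofuran-2-carbaldehyde
Conditions: Dess–Martin periodinane, NaHCO3, CH2Cl2, 0 °C → rt; used crude
Reagents that add atoms: none
Why: Dess–Martin oxidation in buffered, non-basic medium should give the α-acyloxy aldehyde without epimerisation at C2.

Step 5
Reactants: 7 but-2-yn-1-ol
Product: 9 (Z)-3-iodobut-2-en-1-ol, via cyclic alkenylaluminate 8 (not isolated)
Conditions: Red-Al, THF, 0 °C → rt; then I2, THF, −78 → 0 °C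
Reagents that add atoms: iodine, II
Why: Hydroxyl-directed trans-hydroalumination puts aluminium on C3 and hydride on C2, and iodinolysis with retention gives the Z-iodoalkene that fixes the 4Z geometry of the target.

Step 6
Reactants: 9 (Z)-3-iodobut-2-en-1-ol
Product: 10 (Z)-3-iodobut-2-enal
Conditions: MnO2, CH2Cl2, rt, dark; used directly
Reagents that add atoms: none
Why: Neutral allylic oxidation with MnO2 should leave the Z geometry of the β-iodoenal intact.

Step 7
Reactants: 10 (Z)-3-iodobut-2-enal; 11 tert-butyldimethyl(prop-2-yn-1-yloxy)silane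
Product: 13 (4R,5Z)-1-(tert-butyldimethylsilyloxy)-6-iodohept-5-en-2-yn-4-ol, via alkynylzinc 12 (not isolated)
Conditions: Me2Zn, ProPhenol (20 mol %, antipode for the 4R alcohol), Ph3P=O (cat.), toluene, 0–4 °C; 11 premixed, then 10
Reagents that add atoms: none
Why: Zinc/ProPhenol-catalysed enantioselective alkynylation of an enal (Trost alkynylation) sets C6 of the target by catalyst control.

Step 8
Reactants: 13 (4R,5Z)-1-(tert-butyldimethylsilyloxy)-6-iodohept-5-en-2-yn-4-ol
Product: 14 (4R,5Z)-1-(tert-butyldimethylsilyloxy)-6-iodo-4-(4-methoxybenzyloxy)hept-5-en-2-yne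
Conditions: NaH, PMBCl, Bu4NI (cat.), THF/DMF, 0 °C
Reagents that add atoms: 4-methoxybenzyl chloride, COc1ccc(CCl)cc1
Why: Williamson etherification at 0 °C; the PMB ether survives the later acid step and is removable oxidatively next to the angelate.

Step 9
Reactants: 6 (2S,4R)-4-methyl-5-oxotetrahydrofuran-2-carbaldehyde; 14 (4R,5Z)-1-(tert-butyldimethylsilyloxy)-6-iodo-4-(4-methoxybenzyloxy)hept-5-en-2-yne
Product: 15 (3R,5S)-5-[(1R,2Z,4R)-7-(tert-butyldimethylsilyloxy)-1-hydroxy-4-(4-methoxybenzyloxy)-2-methylhept-2-en-5-yn-1-yl]-3-methyldihydrofuran-2(3H)-one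
Conditions: CrCl2, NiCl2 (cat.), DMSO, rt
Reagents that add atoms: none
Why: Nozaki–Hiyama–Kishi coupling in which the alkenylchromium (Z geometry retained) adds only to the aldehyde, and polar Felkin–Anh attack anti to the C2–O bond should give the 2,3-anti (3R) alcohol.

Step 10
Reactants: 15 (3R,5S)-5-[(1R,2Z,4R)-7-(tert-butyldimethylsilyloxy)-1-hydroxy-4-(4-methoxybenzyloxy)-2-methylhept-2-en-5-yn-1-yl]-3-methyldihydrofuran-2(3H)-one
Product: 16 methyl (2R)-3-{(4S,5R)-5-[(2Z,4R)-7-hydroxy-4-(4-methoxybenzyloxy)hept-2-en-5-yn-2-yl]-2,2-dimethyl-1,3-dioxolan-4-yl}-2-methylpropanoate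
Conditions: 2,2-dimethoxypropane/MeOH, CSA (cat.), rt; Et3N quench
Reagents that add atoms: methanol, CO; 2,2-dimethoxypropane, COC(C)(C)OC
Why: Acid-catalysed methanolysis of the γ-lactone is driven by trapping of the freed 2,3-diol as the cis-dioxolane (transacetalisation), and the primary propargylic TBS ether is cleaved in the same medium.

Step 11
Reactants: 16 methyl (2R)-3-{(4S,5R)-5-[(2Z,4R)-7-hydroxy-4-(4-methoxybenzyloxy)hept-2-en-5-yn-2-yl]-2,2-dimethyl-1,3-dioxolan-4-yl}-2-methylpropanoate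
Product: 18 methyl (2R)-3-{(4S,5R)-5-[(2Z,4R,5Z)-7-hydroxy-6-iodo-4-(4-methoxybenzyloxy)hepta-2,5-dien-2-yl]-2,2-dimethyl-1,3-dioxolan-4-yl}-2-methylpropanoate, via alkenylstannane 17 (not isolated)
Conditions: [Cp*RuCl]4 (cat.), Bu3SnH, CH2Cl2, rt; then I2, CH2Cl2, 0 °C
Reagents that add atoms: iodine, II
Why: Ruthenium-catalysed trans-hydrostannation steered by the free propargylic hydroxyl puts tin on C11 and hydrogen on C7 anti, and iododestannylation with retention gives the alkene with C6 and C13 trans and iodine cis to C6.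

Step 12
Reactants: 18 methyl (2R)-3-{(4S,5R)-5-[(2Z,4R,5Z)-7-hydroxy-6-iodo-4-(4-methoxybenzyloxy)hepta-2,5-dien-2-yl]-2,2-dimethyl-1,3-dioxolan-4-yl}-2-methylpropanoate
Product: 19 (2R)-3-{(4S,5R)-5-[(2Z,4R,5Z)-7-hydroxy-6-iodo-4-(4-methoxybenzyloxy)hepta-2,5-dien-2-yl]-2,2-dimethyl-1,3-dioxolan-4-yl}-2-methylpropanoic acid
Conditions: LiOH, THF/MeOH/H2O, 0 °C → rt; then dilute HCl to pH 4, 0 °C
Reagents that add atoms: lithium hydroxide, [Li+].[OH-]
Why: Mild saponification of the methyl ester, which the acetonide, the PMB ether and the alkenyl iodide should tolerate.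

Step 13
Reactants: 19 (2R)-3-{(4S,5R)-5-[(2Z,4R,5Z)-7-hydroxy-6-iodo-4-(4-methoxybenzyloxy)hepta-2,5-dien-2-yl]-2,2-dimethyl-1,3-dioxolan-4-yl}-2-methylpropanoic acid
Product: 21 twelve-membered lactone of 19 closed between C9 and O13 (2S,3R,6R,10R; 4Z; 7Z), via mixed anhydride 20 (not isolated)
Conditions: 2,4,6-trichlorobenzoyl chloride, Et3N, THF, rt; then slow addition to DMAP, toluene, 70 °C, high dilution
Reagents that add atoms: none
Why: Yamaguchi macrolactonisation onto the primary allylic alcohol, helped by the Z-C4=C5 alkene and the cis-dioxolane as turn elements.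

Step 14
Reactants: 21 twelve-membered lactone (ring atoms C9, O, C13, C11, C7, C6, C5, C4, C3, C2, C1, C10)
Product: 23 (2S,3R,4Z,6R,7R,10R)-11-iodo-2,3-(isopropylidenedioxy)-6-(4-methoxybenzyloxy)-12-norgermacra-4,11(13)-dien-9-one, via exocyclic enol ether 22 (not isolated)
Conditions: Cp2TiMe2, toluene, 75 °C, dark; then 125 °C, sealed tube
Reagents that add atoms: dimethyltitanocene, [CH3-].[CH3-].C1=C[CH-]C=C1.C1=C[CH-]C=C1.[Ti+4]
Why: Dimethyltitanocene methylenates the lactone carbonyl of 21 to the exocyclic enol ether 22 (C9=C8H2), whose allyl vinyl ether unit C8=C9–O–C13–C11=C7 then undergoes a concerted thermal [3,3] (Claisen) shift in which C8 bonds to C7, the C13–O bond breaks and the C9 ketone and the C11=C13 methylene appear, so that O, C13 and C11 leave the ring while C8 enters it (12 → 10 atoms). The closest known reaction types are the Claisen rearrangement of 2-methylene oxacycles made by titanium methylenation of lactones and the Claisen ring contraction of macrolide-derived ketene acetals. The carbocycle is closed by a sigmatropic ring contraction through a six-centre chair-like transition state in which the seven-atom C10–C6 tether bridges C9 and C7 and C6 sits pseudo-equatorial because C6 and C13 are trans on the C7=C11 bond. The new stereocentre C7 is controlled by C6, because A(1,3) strain with the iodine on C11 holds H6 in the alkene plane, so the ring tether (C5) and therefore C8 lie on one face and the C6–OPMB bond on the other, which is the 6,7 relationship of the trans-lactone. The step needs this face selectivity and [3,3] selectivity over Cope rearrangement of the 1,5-diene in the product and over hydrolysis or loss of the alkenyl iodide, which the iodine substituent, the acid-free medium and a temperature held near 125 °C should secure. The driving force is the new C=O bond, which should outweigh the strain of the ten-membered ring.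

Step 15
Reactants: 23 (2S,3R,4Z,6R,7R,10R)-11-iodo-2,3-(isopropylidenedioxy)-6-(4-methoxybenzyloxy)-12-norgermacra-4,11(13)-dien-9-one
Product: 24 (2S,3R,4Z,6R,7R,9S,10R)-11-iodo-2,3-(isopropylidenedioxy)-6-(4-methoxybenzyloxy)-12-norgermacra-4,11(13)-dien-9-ol
Conditions: L-Selectride, THF, −78 °C
Reagents that add atoms: none
Why: Bulky hydride reduction in which peripheral, Felkin-type attack (C10–C1 bond perpendicular to the carbonyl, C10 methyl inside) should give the 9,10-anti (9S) alcohol.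

Step 16
Reactants: 24 (2S,3R,4Z,6R,7R,9S,10R)-11-iodo-2,3-(isopropylidenedioxy)-6-(4-methoxybenzyloxy)-12-norgermacra-4,11(13)-dien-9-ol; 25 angelic acid
Product: 27 9-O-angeloyl derivative of 24, via angelic mixed anhydride 26 (not isolated)
Conditions: 2,4,6-trichlorobenzoyl chloride, Et3N, toluene, rt; then 24, 80 °C, no DMAP
Reagents that add atoms: none
Why: Yamaguchi-type esterification through the mixed anhydride, run without a nucleophilic catalyst so that the Z angelate should not isomerise to the tiglate.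

Step 17
Reactants: 27 (2S,3R,4Z,6R,7R,9S,10R)-9-angeloyloxy-11-iodo-2,3-(isopropylidenedioxy)-6-(4-methoxybenzyloxy)-12-norgermacra-4,11(13)-diene
Product: 28 (2S,3R,4Z,6R,7R,9S,10R)-9-angeloyloxy-11-iodo-2,3-(isopropylidenedioxy)-12-norgermacra-4,11(13)-dien-6-ol
Conditions: DDQ, CH2Cl2/pH 7 buffer, 0 °C
Reagents that add atoms: none
Why: Oxidative cleavage of the PMB ether with DDQ frees the C6 hydroxyl under neutral conditions that spare the angelate, the acetonide and the alkenyl iodide.

Step 18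
Reactants: 28 (2S,3R,4Z,6R,7R,9S,10R)-9-angeloyloxy-11-iodo-2,3-(isopropylidenedioxy)-12-norgermacra-4,11(13)-dien-6-ol
Product: 29 (2S,3R,4Z,6R,7S,9S,10R)-9-angeloyloxy-2,3-(isopropylidenedioxy)germacra-4,11(13)-dien-12,6-olide
Conditions: Pd(PPh3)4 (cat.), CO (1 atm), K2CO3, THF, 50 °C
Reagents that add atoms: carbon monoxide, [C-]#[O+]
Why: Palladium-catalysed cyclocarbonylation of a 3-iodobut-3-en-1-ol unit (oxidative addition, CO insertion, capture of the acyl-palladium by the C6 hydroxyl) gives the α-methylene-γ-lactone, trans-fused because C6 and C7 are already set.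

Step 19
Reactants: 29 (2S,3R,4Z,6R,7S,9S,10R)-9-angeloyloxy-2,3-(isopropylidenedioxy)germacra-4,11(13)-dien-12,6-olide
Product: 30 (2S,3R,4Z,6R,7S,9S,10R)-9-angeloyloxy-2,3-dihydroxygermacra-4,11(13)-dien-12,6-olide (CNP0229085.1)
Conditions: AcOH/H2O (4:1), 40 °C
Reagents that add atoms: none
Why: Mild acetal hydrolysis releases the 2,3-diol without touching the angelate or the α-methylene lactone.

**Compound list**

1 | (S)-5-(hydroxymethyl)dihydrofuran-2(3H)-one | OC[C@@H]1CCC(=O)O1 | starting material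
2 | (S)-5-[(tert-butyldiphenylsilyloxy)methyl]dihydrofuran-2(3H)-one | O=C1CC[C@@H](CO[Si](c2ccccc2)(c2ccccc2)C(C)(C)C)O1 | intermediate
3 | lithium enolate of 2 | [Li]OC1=CC[C@@H](CO[Si](c2ccccc2)(c2ccccc2)C(C)(C)C)O1 | intermediate
4 | (3R,5S)-5-[(tert-butyldiphenylsilyloxy)methyl]-3-methyldihydrofuran-2(3H)-one | O=C1[C@H](C)C[C@@H](CO[Si](c2ccccc2)(c2ccccc2)C(C)(C)C)O1 | intermediate
5 | (3R,5S)-5-(hydroxymethyl)-3-methyldihydrofuran-2(3H)-one | O=C1[C@H](C)C[C@@H](CO)O1 | intermediate
6 | (2S,4R)-4-methyl-5-oxotetrahydrofuran-2-carbaldehyde | O=C1[C@H](C)C[C@@H](C=O)O1 | intermediate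
7 | but-2-yn-1-ol | CC#CCO | starting material
8 | cyclic alkenylaluminate, sodium 2,2-bis(2-methoxyethoxy)-3-methyl-2,5-dihydro-1,2-oxaaluminol-2-uide | CC1=CCO[Al-]1(OCCOC)OCCOC.[Na+] | intermediate
9 | (Z)-3-iodobut-2-en-1-ol | C/C(I)=C/CO | intermediate
10 | (Z)-3-iodobut-2-enal | C/C(I)=C/C=O | intermediate
11 | tert-butyldimethyl(prop-2-yn-1-yloxy)silane | C#CCO[Si](C)(C)C(C)(C)C | starting material
12 | methyl[3-(tert-butyldimethylsilyloxy)prop-1-ynyl]zinc | C[Zn]C#CCO[Si](C)(C)C(C)(C)C | intermediate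
13 | (4R,5Z)-1-(tert-butyldimethylsilyloxy)-6-iodohept-5-en-2-yn-4-ol | C/C(I)=C/[C@@H](O)C#CCO[Si](C)(C)C(C)(C)C | intermediate
14 | (4R,5Z)-1-(tert-butyldimethylsilyloxy)-6-iodo-4-(4-methoxybenzyloxy)hept-5-en-2-yne | C/C(I)=C/[C@@H](OCc1ccc(OC)cc1)C#CCO[Si](C)(C)C(C)(C)C | intermediate
15 | (3R,5S)-5-[(1R,2Z,4R)-7-(tert-butyldimethylsilyloxy)-1-hydroxy-4-(4-methoxybenzyloxy)-2-methylhept-2-en-5-yn-1-yl]-3-methyldihydrofuran-2(3H)-one | O=C1[C@H](C)C[C@@H]([C@H](O)/C(C)=C\[C@@H](OCc2ccc(OC)cc2)C#CCO[Si](C)(C)C(C)(C)C)O1 | intermediate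
16 | methyl (2R)-3-{(4S,5R)-5-[(2Z,4R)-7-hydroxy-4-(4-methoxybenzyloxy)hept-2-en-5-yn-2-yl]-2,2-dimethyl-1,3-dioxolan-4-yl}-2-methylpropanoate | COC(=O)[C@H](C)C[C@@H]1OC(C)(C)O[C@@H]1/C(C)=C\[C@@H](OCc1ccc(OC)cc1)C#CCO | intermediate
17 | methyl (2R)-3-{(4S,5R)-5-[(2Z,4R,5Z)-7-hydroxy-4-(4-methoxybenzyloxy)-6-(tributylstannyl)hepta-2,5-dien-2-yl]-2,2-dimethyl-1,3-dioxolan-4-yl}-2-methylpropanoate | COC(=O)[C@H](C)C[C@@H]1OC(C)(C)O[C@@H]1/C(C)=C\[C@@H](OCc1ccc(OC)cc1)/C=C(\[Sn](CCCC)(CCCC)CCCC)CO | intermediate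
18 | methyl (2R)-3-{(4S,5R)-5-[(2Z,4R,5Z)-7-hydroxy-6-iodo-4-(4-methoxybenzyloxy)hepta-2,5-dien-2-yl]-2,2-dimethyl-1,3-dioxolan-4-yl}-2-methylpropanoate | COC(=O)[C@H](C)C[C@@H]1OC(C)(C)O[C@@H]1/C(C)=C\[C@@H](OCc1ccc(OC)cc1)/C=C(\I)CO | intermediate
19 | (2R)-3-{(4S,5R)-5-[(2Z,4R,5Z)-7-hydroxy-6-iodo-4-(4-methoxybenzyloxy)hepta-2,5-dien-2-yl]-2,2-dimethyl-1,3-dioxolan-4-yl}-2-methylpropanoic acid | OC(=O)[C@H](C)C[C@@H]1OC(C)(C)O[C@@H]1/C(C)=C\[C@@H](OCc1ccc(OC)cc1)/C=C(\I)CO | intermediate
20 | mixed anhydride of 19 with 2,4,6-trichlorobenzoic acid | O=C(OC(=O)[C@H](C)C[C@@H]1OC(C)(C)O[C@@H]1/C(C)=C\[C@@H](OCc1ccc(OC)cc1)/C=C(\I)CO)c1c(Cl)cc(Cl)cc1Cl | intermediate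
21 | twelve-membered lactone of 19 (C9 carboxyl to O13; 2S,3R,6R,10R; 4Z; 7Z; 11-iodo; 2,3-acetonide; 6-O-PMB) | O=C1[C@H](C)C[C@@H]2OC(C)(C)O[C@@H]2/C(C)=C\[C@@H](OCc2ccc(OC)cc2)/C=C(\I)CO1 | intermediate
22 | exocyclic enol ether of 21 (C9=C8H2 in place of C9=O) | C=C1[C@H](C)C[C@@H]2OC(C)(C)O[C@@H]2/C(C)=C\[C@@H](OCc2ccc(OC)cc2)/C=C(\I)CO1 | intermediate
23 | (2S,3R,4Z,6R,7R,10R)-11-iodo-2,3-(isopropylidenedioxy)-6-(4-methoxybenzyloxy)-12-norgermacra-4,11(13)-dien-9-one | O=C1C[C@@H](C(I)=C)[C@H](OCc2ccc(OC)cc2)/C=C(/C)[C@H]2OC(C)(C)O[C@H]2C[C@H]1C | intermediate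
24 | (2S,3R,4Z,6R,7R,9S,10R)-11-iodo-2,3-(isopropylidenedioxy)-6-(4-methoxybenzyloxy)-12-norgermacra-4,11(13)-dien-9-ol | O[C@H]1C[C@@H](C(I)=C)[C@H](OCc2ccc(OC)cc2)/C=C(/C)[C@H]2OC(C)(C)O[C@H]2C[C@H]1C | intermediate
25 | angelic acid, (Z)-2-methylbut-2-enoic acid | C/C=C(/C)C(=O)O | starting material
26 | angelic 2,4,6-trichlorobenzoic mixed anhydride | C/C=C(/C)C(=O)OC(=O)c1c(Cl)cc(Cl)cc1Cl | intermediate
27 | (2S,3R,4Z,6R,7R,9S,10R)-9-angeloyloxy-11-iodo-2,3-(isopropylidenedioxy)-6-(4-methoxybenzyloxy)-12-norgermacra-4,11(13)-diene | C/C=C(/C)C(=O)O[C@H]1C[C@@H](C(I)=C)[C@H](OCc2ccc(OC)cc2)/C=C(/C)[C@H]2OC(C)(C)O[C@H]2C[C@H]1C | intermediate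
28 | (2S,3R,4Z,6R,7R,9S,10R)-9-angeloyloxy-11-iodo-2,3-(isopropylidenedioxy)-12-norgermacra-4,11(13)-dien-6-ol | C/C=C(/C)C(=O)O[C@H]1C[C@@H](C(I)=C)[C@H](O)/C=C(/C)[C@H]2OC(C)(C)O[C@H]2C[C@H]1C | intermediate
29 | (2S,3R,4Z,6R,7S,9S,10R)-9-angeloyloxy-2,3-(isopropylidenedioxy)germacra-4,11(13)-dien-12,6-olide | C=C1C(=O)O[C@@H]2/C=C(/C)[C@H]3OC(C)(C)O[C@H]3C[C@@H](C)[C@@H](OC(=O)/C(C)=C\C)C[C@@H]12 | intermediate
30 | (2S,3R,4Z,6R,7S,9S,10R)-9-angeloyloxy-2,3-dihydroxygermacra-4,11(13)-dien-12,6-olide (CNP0229085.1) | C=C1C(=O)O[C@@H]2/C=C(/C)[C@@H](O)[C@@H](O)C[C@@H](C)[C@@H](OC(=O)/C(C)=C\C)C[C@@H]12 | target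

**Step count and risks**

Total step count: 19. Longest linear sequence: 15 steps (steps 5–8 then 9–19, or steps 1–4 then 9–19).

Steps most likely to fail:

1. Step 14 (methylenation and ring contraction). The titanium reagent may attack the alkenyl iodide or fail to methylenate the α-branched lactone carbonyl. The [3,3] shift may also be outrun by hydrolysis of the enol ether or by Cope rearrangement at the temperature it needs, or C8 may bond to the wrong face of C7. The fallback avoids titanium and makes the ring by a decarboxylative Carroll ring contraction. It sets out from 18: crossed Claisen condensation with the lithium enolate of tert-butyl acetate (LDA, THF, −78 → 0 °C) should give the β-keto tert-butyl ester F1. Heating in dilute toluene (110 °C) should release the acylketene, which the C13 hydroxyl traps to give the fourteen-membered β-keto lactone F2. Further heating (xylene, 140 °C) should bring about the Carroll rearrangement to the β-keto acid F3, which loses carbon dioxide and comes back to the route at 23. The same A(1,3) element at C6 should control C7.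

2. Step 9 (NHK coupling). Facial selectivity of the alkenylchromium addition may be poor (Felkin against anti-Felkin), and the α-acyloxy aldehyde may hydrate or decompose. The fallback sets C3 by reagent-controlled reduction instead of by C–C bond formation. It sets out from 15 obtained as a mixture of C3 epimers: Dess–Martin oxidation should give the Z-enone F4, and Corey–Bakshi–Shibata reduction (Me-CBS antipode chosen for the 3R alcohol, catecholborane, toluene, −78 °C) comes back to the route at 15 as one C3 epimer.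

3. Step 15 (ketone reduction). Hydride may be delivered to the wrong face of the C9 carbonyl, because the conformation of the ten-membered ring rather than local Felkin control may decide. The fallback sets C9 by SN2 inversion. It sets out from 23: reduction under conditions that favour the other face (NaBH4, MeOH, 0 °C) gives the C9-epimeric alcohol F5. Mitsunobu reaction with 4-nitrobenzoic acid (DIAD, PPh3, toluene) should give the inverted 4-nitrobenzoate F6, and methanolysis (K2CO3, MeOH) comes back to the route at 24.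

**Further compounds**

F1 | step 14 | β-keto tert-butyl ester from 18 (tert-butyl 3-oxo ester, C8 and the ester carbon added to C9) | CC(C)(C)OC(=O)CC(=O)[C@H](C)C[C@@H]1OC(C)(C)O[C@@H]1/C(C)=C\[C@@H](OCc1ccc(OC)cc1)/C=C(\I)CO
F2 | step 14 | fourteen-membered β-keto lactone (ester carbonyl on C8 closed to O13) | O=C1CC(=O)[C@H](C)C[C@@H]2OC(C)(C)O[C@@H]2/C(C)=C\[C@@H](OCc2ccc(OC)cc2)/C=C(\I)CO1
F3 | step 14 | β-keto acid, 8-carboxy derivative of 23 | O=C1C(C(O)=O)[C@@H](C(I)=C)[C@H](OCc2ccc(OC)cc2)/C=C(/C)[C@H]2OC(C)(C)O[C@H]2C[C@H]1C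
F4 | step 9 | Z-enone, C3 ketone of 15 | O=C1[C@H](C)C[C@@H](C(=O)/C(C)=C\[C@@H](OCc2ccc(OC)cc2)C#CCO[Si](C)(C)C(C)(C)C)O1
F5 | step 15 | C9-epimeric alcohol (9R epimer of 24) | O[C@@H]1C[C@@H](C(I)=C)[C@H](OCc2ccc(OC)cc2)/C=C(/C)[C@H]2OC(C)(C)O[C@H]2C[C@H]1C
F6 | step 15 | 4-nitrobenzoate of 24 (9S) | O=C(O[C@H]1C[C@@H](C(I)=C)[C@H](OCc2ccc(OC)cc2)/C=C(/C)[C@H]2OC(C)(C)O[C@H]2C[C@H]1C)c1ccc(cc1)[N+](=O)[O-]
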